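**Retrosynthetic overview**

1. Numbering: ring A is C1(=O), C2(OMe), C3(OH), C4(=O), C5(Me), C6(side chain); the all-E hexaprenyl chain is C1'–C24'. The chain is cut at C1'–C2'.
2. Key step: a one-pot, three-component union of a C28 terminal alkyne, AlMe3 and a ring A benzylic chloride. Zirconium-catalysed syn-methylalumination is followed by a zerovalent-nickel benzyl–alkenyl coupling, so the C3'–CH3 bond, the C1'–C2' bond and the 2'E olefin arise together.
3. Enabling feature: C1' sits on C6 of ring A and is benzylic once ring A is held as its aromatic C1/C4 dimethyl ether, so C1'–Cl adds to zerovalent nickel. C2'=C3' with its C3' methyl is the retron of methylmetalation of a terminal alkyne.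
4. Ring A is never closed in the route. It comes as the arene of 2,4,5-trimethoxybenzaldehyde; the C3 oxygen enters by lithiation between two methoxyls and C1' by para-formylation. The quinone is unveiled last by oxidative demethylation at C1/C4, with loss of the C3 silyl group.
5. Chain: farnesyl sulfone plus 8-bromogeranyl acetate (sulfone alkylation, reductive desulfonylation) gives geranylfarnesol, then the bromide and a propargyl unit.

Key step: step 14

Assumption: sulfone 7 is carried as a racemate at its sulfonyl-bearing carbon, which is removed in step 5; compounds 1, 3, 11, 15 and 24 are taken as catalogue materials.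

**Route**

Step 1
Reactants: 1 (2E,6E)-farnesyl bromide
Product: 2 (2E,6E)-farnesyl phenyl sulfone
Conditions: PhSO2Na (1.3 equiv), DMF, rt
Reagents that add atoms: sodium benzenesulfinate [Na+].[O-]S(=O)c1ccccc1
Why: SN2 S-alkylation of the sulfinate at the primary allylic carbon should give the sulfone with the 2E olefin untouched and installs the anion-stabilising group for step 4.

Step 2
Reactants: 3 geranyl acetate
Product: 4 (2E,6E)-8-hydroxy-3,7-dimethylocta-2,6-dien-1-yl acetate
Conditions: SeO2 (0.1 equiv), t-BuOOH (3 equiv), salicylic acid (0.1 equiv), CH2Cl2, rt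
Reagents that add atoms: tert-butyl hydroperoxide CC(C)(C)OO
Why: Riley allylic oxidation (ene reaction then [2,3]-sigmatropic shift) should hydroxylate the E-methyl of the terminal isopropylidene, because the C2=C3 olefin is deactivated by the allylic acetate, and the ene/[2,3] sequence fixes the 6E geometry.

Step 3
Reactants: 4 (2E,6E)-8-hydroxy-3,7-dimethylocta-2,6-dien-1-yl acetate
Product: 5 (2E,6E)-8-bromo-3,7-dimethylocta-2,6-dien-1-yl acetate
Conditions: CBr4 (1.2 equiv), PPh3 (1.25 equiv), CH2Cl2, 0 °C
Reagents that add atoms: carbon tetrabromide BrC(Br)(Br)Br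
Why: Appel bromination under neutral conditions should convert the primary allylic alcohol into the bromide without allylic transposition or loss of the acetate.

Step 4
Reactants: 2 (2E,6E)-farnesyl phenyl sulfone, 5 (2E,6E)-8-bromo-3,7-dimethylocta-2,6-dien-1-yl acetate
Product: 7 (2E,6E,10E,14E)-3,7,11,15,19-pentamethyl-9-(phenylsulfonyl)icosa-2,6,10,14,18-pentaen-1-yl acetate (racemic at C9), via α-lithiated farnesyl phenyl sulfone 6 (not isolated)
Conditions: 2, n-BuLi (1.0 equiv), THF/DMPU (6:1), −78 °C; then 5, −78 → −40 °C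
Reagents that add atoms: none
Why: Sulfone alkylation (Biellmann-type coupling): the α-sulfonyl allyl anion should displace the primary allylic bromide by SN2 at −78 °C faster than it attacks the acetate, joining C15 and C10 head to tail; the new C9 stereocentre forms as a racemate and is erased in step 5.

Step 5
Reactants: 7 (2E,6E,10E,14E)-3,7,11,15,19-pentamethyl-9-(phenylsulfonyl)icosa-2,6,10,14,18-pentaen-1-yl acetate
Product: 9 (2E,6E,10E,14E)-geranylfarnesol, via hydroxy sulfone lithium alkoxide 8 (not isolated)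
Conditions: LiBHEt3 (5 equiv), THF, 0 °C, 20 min; then PdCl2(dppp) (5 mol %), 0 °C → rt
Reagents that add atoms: none
Why: Hydride reduction should first cleave the acetate to an alkoxide that zerovalent palladium does not ionise, after which palladium-catalysed reductive desulfonylation (hydride capture of the π-allyl palladium species at its less substituted terminus) should replace the sulfonyl group by hydrogen and keep the 10E trisubstituted olefin in place.

Step 6
Reactants: 9 (2E,6E,10E,14E)-geranylfarnesol
Product: 10 (2E,6E,10E,14E)-geranylfarnesyl bromide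
Conditions: CBr4 (1.2 equiv), PPh3 (1.25 equiv), CH2Cl2, 0 °C
Reagents that add atoms: carbon tetrabromide BrC(Br)(Br)Br
Why: Appel bromination of the primary allylic alcohol under neutral conditions should give the bromide with the 2E olefin and the acid-sensitive polyene intact.

Step 7
Reactants: 10 (2E,6E,10E,14E)-geranylfarnesyl bromide, 11 1-(trimethylsilyl)propyne
Product: 14 (5E,9E,13E,17E)-6,10,14,18,22-pentamethyltricosa-5,9,13,17,21-pentaen-1-yne, via 3-lithio-1-(trimethylsilyl)propyne 12 (not isolated), via silyl-capped C28 enyne 13 (not isolated)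
Conditions: 11 (1.5 equiv), n-BuLi (1.4 equiv), THF, −78 °C; then 10, −78 °C → rt; then MeOH, K2CO3 (0.2 equiv), rt
Reagents that add atoms: none
Why: SN2 alkylation of the silyl-blocked propargyl anion at the primary allylic bromide (the silyl group suppresses allenyl products) followed by base-catalysed protodesilylation should give the terminal alkyne without touching the skipped olefins.

Step 8
Reactants: 15 2,4,5-trimethoxybenzaldehyde
Product: 16 1,2,4-trimethoxy-5-methylbenzene
Conditions: H2 (4 bar), Pd/C (10 wt %), AcOH, 50 °C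
Reagents that add atoms: none
Why: Catalytic hydrogenolysis of an electron-rich benzaldehyde, through the benzylic alcohol, should stop cleanly at the methylarene.

Step 9
Reactants: 16 1,2,4-trimethoxy-5-methylbenzene
Product: 19 2,3,6-trimethoxy-5-methylphenol, via aryllithium 17 (not isolated), via dimethyl arylboronate 18 (not isolated)
Conditions: n-BuLi (1.2 equiv), TMEDA (1.2 equiv), THF, 0 °C → rt; B(OMe)3 (1.5 equiv), −78 °C → rt; then AcOH, 30% aq. H2O2, 0 °C → rt
Reagents that add atoms: hydrogen peroxide OO
Why: Directed ortho-metalation should occur at the only ring C–H flanked by two methoxyl groups, and borylation followed by oxidative aryl migration from boron to oxygen should place the hydroxyl between those methoxyls (the future C3–OH).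

Step 10
Reactants: 19 2,3,6-trimethoxy-5-methylphenol
Product: 20 4-hydroxy-2,3,5-trimethoxy-6-methylbenzaldehyde
Conditions: Cl2CHOMe (1.3 equiv), TiCl4 (2.2 equiv), CH2Cl2, −10 → 0 °C; then ice-cold 1 M HCl
Reagents that add atoms: dichloromethyl methyl ether COC(Cl)Cl; water O
Why: Rieche formylation has only one unsubstituted ring position to attack, the one para to the hydroxyl, so the future C1' carbon should enter without any regiochemical choice.

Step 11
Reactants: 20 4-hydroxy-2,3,5-trimethoxy-6-methylbenzaldehyde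
Product: 21 4-[(tert-butyldimethylsilyl)oxy]-2,3,5-trimethoxy-6-methylbenzaldehyde
Conditions: TBSCl (1.3 equiv), imidazole (2.5 equiv), DMF, rt
Reagents that add atoms: tert-butyldimethylsilyl chloride CC(C)(C)[Si](C)(C)Cl
Why: Imidazole-promoted O-silylation of the acidic para-formyl phenol should mask the future C3 hydroxyl as an ether that is inert to alanes and zerovalent nickel.

Step 12
Reactants: 21 4-[(tert-butyldimethylsilyl)oxy]-2,3,5-trimethoxy-6-methylbenzaldehyde
Product: 22 {4-[(tert-butyldimethylsilyl)oxy]-2,3,5-trimethoxy-6-methylphenyl}methanol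
Conditions: NaBH4 (1.0 equiv), THF/MeOH (4:1), 0 °C
Reagents that add atoms: none
Why: Borohydride reduction of the aldehyde should give the benzylic alcohol and leave the aryl silyl ether intact at 0 °C.

Step 13
Reactants: 22 {4-[(tert-butyldimethylsilyl)oxy]-2,3,5-trimethoxy-6-methylphenyl}methanol
Product: 23 tert-butyl[4-(chloromethyl)-2,3,6-trimethoxy-5-methylphenoxy]dimethylsilane
Conditions: PPh3 (1.3 equiv), CCl4/CH2Cl2 (1:2), rt
Reagents that add atoms: carbon tetrachloride ClC(Cl)(Cl)Cl
Why: Appel chlorination should convert the electron-rich benzylic alcohol into the chloride under neutral conditions that spare the silyl ether.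

Step 14
Reactants: 14 (5E,9E,13E,17E)-6,10,14,18,22-pentamethyltricosa-5,9,13,17,21-pentaen-1-yne, 24 trimethylaluminium, 23 tert-butyl[4-(chloromethyl)-2,3,6-trimethoxy-5-methylphenoxy]dimethylsilane
Product: 26 tert-butyl{4-[(2E,6E,10E,14E,18E)-3,7,11,15,19,23-hexamethyltetracosa-2,6,10,14,18,22-hexaen-1-yl]-2,3,6-trimethoxy-5-methylphenoxy}dimethylsilane, via (E)-alkenyldimethylalane 25 (not isolated)
Conditions: 14 (1.2 equiv), AlMe3 (2.4 equiv), Cp2ZrCl2 (0.25 equiv), ClCH2CH2Cl, 0 °C → rt; volatiles and excess AlMe3 removed in vacuo, THF; then 23 (1.0 equiv), NiCl2(PPh3)2 (3 mol %) pre-reduced with n-BuLi (6 mol %), THF, 0 °C → rt; cold 1 M HCl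
Reagents that add atoms: none
Why: Cp2ZrCl2 and AlMe3 form a bimetallic methyl species that adds methyl and metal syn across the terminal alkyne of 14 with methyl on the internal carbon, giving alane 25 after zirconium-to-aluminium exchange; zerovalent nickel then adds oxidatively to the benzylic C–Cl bond of 23, the alkenyl group passes from aluminium to nickel, and reductive elimination forms the C1'–C2' bond. The closest known reaction type is the Negishi zirconium-catalysed methylalumination of terminal alkynes followed in the same pot by nickel-catalysed benzyl–alkenyl cross-coupling with chloromethylated polymethoxytoluenes. No ring is closed and no stereocentre is created; the only stereochemical element, the 2'E double bond, is fixed by the syn addition and by retention of alkenyl geometry through transmetalation and reductive elimination. The step needs methyl delivery to the internal alkyne carbon, which the unbranched terminal alkyne secures, reaction at the alkyne only, which holds because the five trisubstituted olefins do not insert under these conditions, and coupling at the sp3 C–Cl bond only, which holds because the aryl C–O bonds of the methoxyl and silyloxy groups are inert to zerovalent nickel at 0 °C. Removal of excess AlMe3 before the nickel stage should suppress methyl transfer to the benzylic carbon.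

Step 15
Reactants: 26 tert-butyl{4-[(2E,6E,10E,14E,18E)-3,7,11,15,19,23-hexamethyltetracosa-2,6,10,14,18,22-hexaen-1-yl]-2,3,6-trimethoxy-5-methylphenoxy}dimethylsilane
Product: 28 3-demethylubiquinone-6, via silyloxyquinone 27 (not isolated)
Conditions: (NH4)2Ce(NO3)6 (2.5 equiv), MeCN/CH2Cl2/H2O, 0 °C; then crude in THF/AcOH/H2O (3:1:1), rt
Reagents that add atoms: water O
Why: Oxidative demethylation by tetravalent cerium (arene radical cation, water adding at C1 and C4, the only para-dioxygenated pair) should give the para-quinone, and the C3 silyl ether, by then a vinylogous silyl ester, should hydrolyse in aqueous acetic acid to free the C3 hydroxyl.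

**Compound list**

1 | (2E,6E)-farnesyl bromide [(2E,6E)-1-bromo-3,7,11-trimethyldodeca-2,6,10-triene] | BrC/C=C(\C)CC/C=C(\C)CCC=C(C)C | starting material
2 | (2E,6E)-farnesyl phenyl sulfone | O=S(=O)(C/C=C(\C)CC/C=C(\C)CCC=C(C)C)c1ccccc1 | intermediate
3 | geranyl acetate [(2E)-3,7-dimethylocta-2,6-dien-1-yl acetate] | CC(=O)OC/C=C(\C)CCC=C(C)C | starting material
4 | (2E,6E)-8-hydroxy-3,7-dimethylocta-2,6-dien-1-yl acetate | CC(=O)OC/C=C(\C)CC/C=C(\C)CO | intermediate
5 | (2E,6E)-8-bromo-3,7-dimethylocta-2,6-dien-1-yl acetate | CC(=O)OC/C=C(\C)CC/C=C(\C)CBr | intermediate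
6 | α-lithiated farnesyl phenyl sulfone | [Li]C(S(=O)(=O)c1ccccc1)/C=C(\C)CC/C=C(\C)CCC=C(C)C | intermediate (not isolated)
7 | (2E,6E,10E,14E)-3,7,11,15,19-pentamethyl-9-(phenylsulfonyl)icosa-2,6,10,14,18-pentaen-1-yl acetate, racemic at C9 | CC(=O)OC/C=C(\C)CC/C=C(\C)CC(S(=O)(=O)c1ccccc1)/C=C(\C)CC/C=C(\C)CCC=C(C)C | intermediate
8 | lithium alkoxide of the hydroxy sulfone from 7 | [Li]OC/C=C(\C)CC/C=C(\C)CC(S(=O)(=O)c1ccccc1)/C=C(\C)CC/C=C(\C)CCC=C(C)C | intermediate (not isolated)
9 | (2E,6E,10E,14E)-geranylfarnesol [(2E,6E,10E,14E)-3,7,11,15,19-pentamethylicosa-2,6,10,14,18-pentaen-1-ol] | OC/C=C(\C)CC/C=C(\C)CC/C=C(\C)CC/C=C(\C)CCC=C(C)C | intermediate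
10 | (2E,6E,10E,14E)-geranylfarnesyl bromide | BrC/C=C(\C)CC/C=C(\C)CC/C=C(\C)CC/C=C(\C)CCC=C(C)C | intermediate
11 | 1-(trimethylsilyl)propyne | CC#C[Si](C)(C)C | starting material
12 | 3-lithio-1-(trimethylsilyl)propyne | [Li]CC#C[Si](C)(C)C | intermediate (not isolated)
13 | trimethyl[(5E,9E,13E,17E)-6,10,14,18,22-pentamethyltricosa-5,9,13,17,21-pentaen-1-yn-1-yl]silane | C[Si](C)(C)C#CCC/C=C(\C)CC/C=C(\C)CC/C=C(\C)CC/C=C(\C)CCC=C(C)C | intermediate (not isolated)
14 | (5E,9E,13E,17E)-6,10,14,18,22-pentamethyltricosa-5,9,13,17,21-pentaen-1-yne | C#CCC/C=C(\C)CC/C=C(\C)CC/C=C(\C)CC/C=C(\C)CCC=C(C)C | intermediate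
15 | 2,4,5-trimethoxybenzaldehyde | COc1cc(OC)c(C=O)cc1OC | starting material
16 | 1,2,4-trimethoxy-5-methylbenzene | COc1cc(OC)c(C)cc1OC | intermediate
17 | (2,3,6-trimethoxy-5-methylphenyl)lithium | [Li]c1c(OC)c(C)cc(OC)c1OC | intermediate (not isolated)
18 | dimethyl (2,3,6-trimethoxy-5-methylphenyl)boronate | COB(OC)c1c(OC)c(C)cc(OC)c1OC | intermediate (not isolated)
19 | 2,3,6-trimethoxy-5-methylphenol | Oc1c(OC)c(C)cc(OC)c1OC | intermediate
20 | 4-hydroxy-2,3,5-trimethoxy-6-methylbenzaldehyde | O=Cc1c(C)c(OC)c(O)c(OC)c1OC | intermediate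
21 | 4-[(tert-butyldimethylsilyl)oxy]-2,3,5-trimethoxy-6-methylbenzaldehyde | O=Cc1c(C)c(OC)c(O[Si](C)(C)C(C)(C)C)c(OC)c1OC | intermediate
22 | {4-[(tert-butyldimethylsilyl)oxy]-2,3,5-trimethoxy-6-methylphenyl}methanol | OCc1c(C)c(OC)c(O[Si](C)(C)C(C)(C)C)c(OC)c1OC | intermediate
23 | tert-butyl[4-(chloromethyl)-2,3,6-trimethoxy-5-methylphenoxy]dimethylsilane | ClCc1c(C)c(OC)c(O[Si](C)(C)C(C)(C)C)c(OC)c1OC | intermediate
24 | trimethylaluminium | C[Al](C)C | starting material
25 | dimethyl[(1E,5E,9E,13E,17E)-2,6,10,14,18,22-hexamethyltricosa-1,5,9,13,17,21-hexaen-1-yl]alane | C[Al](C)/C=C(\C)CC/C=C(\C)CC/C=C(\C)CC/C=C(\C)CC/C=C(\C)CCC=C(C)C | intermediate (not isolated)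
26 | tert-butyl{4-[(2E,6E,10E,14E,18E)-3,7,11,15,19,23-hexamethyltetracosa-2,6,10,14,18,22-hexaen-1-yl]-2,3,6-trimethoxy-5-methylphenoxy}dimethylsilane | CC(C)(C)[Si](C)(C)Oc1c(OC)c(C)c(C/C=C(\C)CC/C=C(\C)CC/C=C(\C)CC/C=C(\C)CC/C=C(\C)CCC=C(C)C)c(OC)c1OC | intermediate
27 | 3-[(tert-butyldimethylsilyl)oxy]-2-methoxy-5-methyl-6-[(2E,6E,10E,14E,18E)-3,7,11,15,19,23-hexamethyltetracosa-2,6,10,14,18,22-hexaen-1-yl]cyclohexa-2,5-diene-1,4-dione | COC1=C(O[Si](C)(C)C(C)(C)C)C(=O)C(C)=C(C/C=C(\C)CC/C=C(\C)CC/C=C(\C)CC/C=C(\C)CC/C=C(\C)CCC=C(C)C)C1=O | intermediate (not isolated)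
28 | 3-demethylubiquinone-6 [3-hydroxy-2-methoxy-5-methyl-6-[(2E,6E,10E,14E,18E)-3,7,11,15,19,23-hexamethyltetracosa-2,6,10,14,18,22-hexaen-1-yl]cyclohexa-2,5-diene-1,4-dione] | COC1=C(O)C(=O)C(C)=C(C/C=C(\C)CC/C=C(\C)CC/C=C(\C)CC/C=C(\C)CC/C=C(\C)CCC=C(C)C)C1=O | target

**Totals**

Total step count: 15.
Longest linear sequence: 8 steps (steps 2–7, 14, 15; the arene branch, steps 8–13, 14, 15, is equally long).

**Steps most likely to fail**

Step 14. The methylalumination may stay incomplete or lose regiocontrol, the alkenyl–aluminium bond may be protonated by adventitious moisture, and at the nickel stage the benzylic chloride may dimerise reductively or take up methyl from residual AlMe3. The fallback sets out from 14 and 23, returns at 26, and reverses the polarity of the union. Alkyne 14 is methylaluminated as before to 25, which is quenched with I2 in THF at −30 °C to give the (1E,5E,9E,13E,17E)-1-iodo-2,6,10,14,18,22-hexamethyltricosa-1,5,9,13,17,21-hexaene F1. Chloride 23 is treated with Zn dust and LiCl in THF to give the {4-[(tert-butyldimethylsilyl)oxy]-2,3,5-trimethoxy-6-methylbenzyl}zinc chloride F2. Negishi coupling of F1 with F2 under Pd(PPh3)4 catalysis in THF at rt should then deliver 26 with retention of the E geometry.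

Step 15. The oxidation may proceed in the ortho sense, the silyl group may be lost early so that a free phenol is over-oxidised, and the polyene may be attacked by excess oxidant. The fallback sets out from 26, returns at 28, and replaces the silyl ether by an electron-withdrawing ester before oxidation. Desilylation with n-Bu4NF in THF at 0 °C gives the 4-hexaprenyl-2,3,6-trimethoxy-5-methylphenol F3. Acetylation with Ac2O, pyridine and DMAP gives the corresponding aryl acetate F4. Oxidation with (NH4)2Ce(NO3)6 in MeCN/H2O at 0 °C, to which the acetate is inert, gives the 3-acetoxy-2-methoxy-5-methyl-6-hexaprenyl-1,4-benzoquinone F5. Brief methanolysis of this vinylogous anhydride with K2CO3 in MeOH at 0 °C under argon, then acidification, should give 28.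

Step 5. Hydride capture of the π-allyl palladium intermediate may cause allylic transposition or E/Z erosion, and the allylic C–O bond may be hydrogenolysed if the acetate is not fully cleaved before the palladium salt is added. The fallback sets out from 7, returns at 9, and replaces the palladium–hydride substitution by an electron-transfer C–S cleavage on the free alcohol. Methanolysis with K2CO3 in MeOH at rt gives the (2E,6E,10E,14E)-3,7,11,15,19-pentamethyl-9-(phenylsulfonyl)icosa-2,6,10,14,18-pentaen-1-ol F6. Dissolving-metal desulfonylation with Li in EtNH2/THF at −78 °C should then give 9.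

**Further compounds**

F1 | step 14 | (1E,5E,9E,13E,17E)-1-iodo-2,6,10,14,18,22-hexamethyltricosa-1,5,9,13,17,21-hexaene | I/C=C(\C)CC/C=C(\C)CC/C=C(\C)CC/C=C(\C)CC/C=C(\C)CCC=C(C)C
F2 | step 14 | {4-[(tert-butyldimethylsilyl)oxy]-2,3,5-trimethoxy-6-methylbenzyl}zinc chloride | Cl[Zn]Cc1c(C)c(OC)c(O[Si](C)(C)C(C)(C)C)c(OC)c1OC
F3 | step 15 | 4-[(2E,6E,10E,14E,18E)-3,7,11,15,19,23-hexamethyltetracosa-2,6,10,14,18,22-hexaen-1-yl]-2,3,6-trimethoxy-5-methylphenol | Oc1c(OC)c(C)c(C/C=C(\C)CC/C=C(\C)CC/C=C(\C)CC/C=C(\C)CC/C=C(\C)CCC=C(C)C)c(OC)c1OC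
F4 | step 15 | 4-[(2E,6E,10E,14E,18E)-3,7,11,15,19,23-hexamethyltetracosa-2,6,10,14,18,22-hexaen-1-yl]-2,3,6-trimethoxy-5-methylphenyl acetate | CC(=O)Oc1c(OC)c(C)c(C/C=C(\C)CC/C=C(\C)CC/C=C(\C)CC/C=C(\C)CC/C=C(\C)CCC=C(C)C)c(OC)c1OC
F5 | step 15 | 3-acetoxy-2-methoxy-5-methyl-6-[(2E,6E,10E,14E,18E)-3,7,11,15,19,23-hexamethyltetracosa-2,6,10,14,18,22-hexaen-1-yl]cyclohexa-2,5-diene-1,4-dione | COC1=C(OC(C)=O)C(=O)C(C)=C(C/C=C(\C)CC/C=C(\C)CC/C=C(\C)CC/C=C(\C)CC/C=C(\C)CCC=C(C)C)C1=O
F6 | step 5 | (2E,6E,10E,14E)-3,7,11,15,19-pentamethyl-9-(phenylsulfonyl)icosa-2,6,10,14,18-pentaen-1-ol, racemic at C9 | OC/C=C(\C)CC/C=C(\C)CC(S(=O)(=O)c1ccccc1)/C=C(\C)CC/C=C(\C)CCC=C(C)C
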